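## Retrosynthetic overview

1. Target 20 is unmasked from the threo carbinol 17 (O9 silyl ether, O5' benzyl ether, a 3-aryl-4,5-dihydroisoxazole as the latent 3-hydroxypropanoyl chain on ring B) by fluoride, Raney Ni N–O hydrogenolysis and debenzylation.
2. Key disconnection C1–C7: 17 comes from 3,4-dimethoxyphenylmagnesium bromide 16 (ring A) and the (S)-2-aryloxy-3-silyloxypropanal 14. The plan rests on C7 being a benzylic carbinol directly beside the C8 aryl ether: the C8–O–C4' oxygen, backed by the ortho methoxy oxygen on C3' of ring B, can hold magnesium next to a C7 aldehyde.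
3. 14 comes from the prochiral 2-aryloxypropane-1,3-diol 10 by lipase desymmetrisation, silylation, deacetylation and oxidation; 10 comes from 5-hydroxyvanillin 1, benzyl bromide, diethyl bromomalonate 3 and ethylene 7.
4. Ordering on ring B: the formyl group travels as its oxime through the ester reduction (LiBH4 spares the oxime, whereas LiAlH4 would destroy an isoxazoline) and becomes the isoxazoline only at the diol stage, because a nitrile oxide tolerates neither a free phenol nor the acidic malonate C–H.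
5. Rings: both benzene rings are bought; the only ring made is the temporary isoxazoline (step 5), opened again in step 13; the key step closes no ring.

Key step: step 11

Remark on numbering: positions follow 8-O-4' neolignan usage (ring A = 3,4-dimethoxyphenyl on C7; C7–C8–C9 = propane chain; ring B = the aryloxy ring, C4' bearing the ether oxygen and C1' the three-carbon keto chain).

Assumption: the lipase is taken to acylate the pro-S hydroxymethyl group of diol 10, the sense expected for 2-O-substituted propane-1,3-diols with Burkholderia cepacia lipase; the enzyme is to be confirmed by a short screen.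

## Route

Step 1
Reactants: 1 3,4-dihydroxy-5-methoxybenzaldehyde
Product: 2 3-(benzyloxy)-4-hydroxy-5-methoxybenzaldehyde
Conditions: NaH (2.2 equiv), DMSO, rt; BnBr (1.0 equiv), rt; aq. HCl work-up
Reagents that add atoms: benzyl bromide, BrCc1ccccc1
Why: Williamson etherification through the catechol dianion, in which the 4-phenoxide is delocalised into the para formyl group and flanked by two ortho oxygens, so the single equivalent of benzyl bromide should be taken by the more nucleophilic 3-phenoxide.

Step 2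
Reactants: 2 3-(benzyloxy)-4-hydroxy-5-methoxybenzaldehyde; 3 diethyl bromomalonate
Product: 4 diethyl 2-[2-(benzyloxy)-4-formyl-6-methoxyphenoxy]malonate
Conditions: K2CO3, DMF, rt
Reagents that add atoms: none
Why: Williamson etherification, the phenoxide displacing the doubly activated bromide by SN2 while the electron-rich aldehyde stays a spectator.

Step 3
Reactants: 4 diethyl 2-[2-(benzyloxy)-4-formyl-6-methoxyphenoxy]malonate
Product: 5 diethyl 2-{2-(benzyloxy)-4-[(E)-(hydroxyimino)methyl]-6-methoxyphenoxy}malonate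
Conditions: NH2OH·HCl (1.1 equiv), NaOAc, EtOH, 0 °C to rt
Reagents that add atoms: hydroxylamine hydrochloride, Cl.NO
Why: Oxime condensation, far faster at the aldehyde than aminolysis of the esters under acetate buffer; the oxime protects the formyl carbon from hydride and is the later nitrile oxide precursor.

Step 4
Reactants: 5 diethyl 2-{2-(benzyloxy)-4-[(E)-(hydroxyimino)methyl]-6-methoxyphenoxy}malonate
Product: 6 (E)-3-(benzyloxy)-4-[(1,3-dihydroxypropan-2-yl)oxy]-5-methoxybenzaldehyde oxime
Conditions: LiBH4 (3 equiv), THF, 0 °C to rt; aq. NH4Cl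
Reagents that add atoms: none
Why: Borohydride reduction of both ester groups to the prochiral 1,3-diol; the aldoxime and the benzyl ether are inert to LiBH4.

Step 5
Reactants: 6 (E)-3-(benzyloxy)-4-[(1,3-dihydroxypropan-2-yl)oxy]-5-methoxybenzaldehyde oxime; 7 ethylene
Product: 10 2-[2-(benzyloxy)-4-(4,5-dihydro-1,2-oxazol-3-yl)-6-methoxyphenoxy]propane-1,3-diol, via hydroximoyl chloride 8 (not isolated), via nitrile oxide 9 (not isolated)
Conditions: NCS, DMF, rt; then ethylene (5 bar), Et3N (slow addition), CH2Cl2, 0 °C to rt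
Reagents that add atoms: none
Why: Huisgen nitrile oxide cycloaddition: NCS chlorinates the aldoxime to 8, Et3N eliminates HCl to nitrile oxide 9, and excess ethylene traps it as the 3-aryl-4,5-dihydroisoxazole faster than it dimerises; the free primary alcohols do not interfere and the diol stays prochiral.

Step 6
Reactants: 10 2-[2-(benzyloxy)-4-(4,5-dihydro-1,2-oxazol-3-yl)-6-methoxyphenoxy]propane-1,3-diol
Product: 11 (2S)-2-[2-(benzyloxy)-4-(4,5-dihydro-1,2-oxazol-3-yl)-6-methoxyphenoxy]-3-hydroxypropyl acetate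
Conditions: immobilised lipase from Burkholderia cepacia, vinyl acetate, t-BuOMe, rt, stopped at the monoacetate stage
Reagents that add atoms: vinyl acetate, C=COC(C)=O
Why: Lipase-catalysed desymmetrising transesterification, made irreversible by tautomerisation of the released vinyl alcohol; the enzyme's choice of the pro-S hydroxymethyl group sets the C8 stereocentre as (S).

Step 7
Reactants: 11 (2S)-2-[2-(benzyloxy)-4-(4,5-dihydro-1,2-oxazol-3-yl)-6-methoxyphenoxy]-3-hydroxypropyl acetate
Product: 12 (2R)-2-[2-(benzyloxy)-4-(4,5-dihydro-1,2-oxazol-3-yl)-6-methoxyphenoxy]-3-[(triisopropylsilyl)oxy]propyl acetate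
Conditions: TIPSOTf, 2,6-lutidine, CH2Cl2, −78 °C
Reagents that add atoms: triisopropylsilyl trifluoromethanesulfonate, CC(C)[Si](C(C)C)(C(C)C)OS(=O)(=O)C(F)(F)F
Why: Silylation of the free primary alcohol with a silyl triflate, fast at low temperature so that 1,3-acetyl migration (which would racemise C8) cannot compete; the descriptor changes to R only through the priority rules.

Step 8
Reactants: 12 (2R)-2-[2-(benzyloxy)-4-(4,5-dihydro-1,2-oxazol-3-yl)-6-methoxyphenoxy]-3-[(triisopropylsilyl)oxy]propyl acetate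
Product: 13 (2R)-2-[2-(benzyloxy)-4-(4,5-dihydro-1,2-oxazol-3-yl)-6-methoxyphenoxy]-3-[(triisopropylsilyl)oxy]propan-1-ol
Conditions: K2CO3 (0.2 equiv), MeOH, 0 °C
Reagents that add atoms: none
Why: Zemplén-type methanolysis of the acetate; the bulky triisopropylsilyl ether should resist both cleavage and O-to-O migration under these mild conditions, so C8 keeps its configuration.

Step 9
Reactants: 13 (2R)-2-[2-(benzyloxy)-4-(4,5-dihydro-1,2-oxazol-3-yl)-6-methoxyphenoxy]-3-[(triisopropylsilyl)oxy]propan-1-ol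
Product: 14 (2S)-2-[2-(benzyloxy)-4-(4,5-dihydro-1,2-oxazol-3-yl)-6-methoxyphenoxy]-3-[(triisopropylsilyl)oxy]propanal
Conditions: DMP, CH2Cl2, 0 °C to rt; cold aq. NaHCO3/Na2S2O3 wash; used at once without chromatography
Reagents that add atoms: none
Why: Dess–Martin oxidation of the primary alcohol under non-basic conditions, chosen so that the epimerisable α-aryloxy centre C8 is not disturbed.

Step 10
Reactants: 15 4-bromo-1,2-dimethoxybenzene
Product: 16 3,4-dimethoxyphenylmagnesium bromide
Conditions: Mg turnings, I2 (cat.), Et2O, reflux; titrated and used as the ether solution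
Reagents that add atoms: magnesium, [Mg]
Why: Grignard formation by insertion of magnesium into the aryl C–Br bond, carried out in diethyl ether so that no strongly donating solvent enters the key step.

Step 11
Reactants: 14 (2S)-2-[2-(benzyloxy)-4-(4,5-dihydro-1,2-oxazol-3-yl)-6-methoxyphenoxy]-3-[(triisopropylsilyl)oxy]propanal; 16 3,4-dimethoxyphenylmagnesium bromide
Product: 17 (1S,2S)-2-[2-(benzyloxy)-4-(4,5-dihydro-1,2-oxazol-3-yl)-6-methoxyphenoxy]-1-(3,4-dimethoxyphenyl)-3-[(triisopropylsilyl)oxy]propan-1-ol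
Conditions: MgBr2·OEt2 (1.5 equiv), CH2Cl2, −78 °C; then 16 (2 equiv, Et2O), −78 °C; sat. aq. NH4Cl
Reagents that add atoms: none
Why: The aryl Grignard reagent adds 1,2 to the C7 formyl carbon through a Cram chelate in which magnesium is bound by the carbonyl oxygen and the C8 aryloxy oxygen, with the ortho methoxy and benzyloxy oxygens of ring B as further donors, so that C7=O and C8–O lie syn-periplanar in a five-membered chelate. The closest known reaction type is the chelation-controlled addition of Grignard reagents to α-alkoxy aldehydes, which gives syn 1,2-diol monoethers. No ring is closed; the step forms one skeletal bond (C1–C7) and one stereocentre (C7). The aryl group should enter on the chelate face that carries the C8 hydrogen, away from the C9 silyloxymethyl arm, which for the (S)-aldehyde gives the (7S) carbinol, that is the threo (7S,8S) pair. The selectivity needed is 1,2-syn over the Felkin-type erythro mode; it is secured by the α-oxygen chelate, by the bulky triisopropylsilyl ether that keeps O9 from competing as a donor, and by excluding tetrahydrofuran. The C8 configuration is kept by using the freshly made aldehyde at −78 °C, where carbonyl addition should outrun enolisation.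

Step 12
Reactants: 17 (1S,2S)-2-[2-(benzyloxy)-4-(4,5-dihydro-1,2-oxazol-3-yl)-6-methoxyphenoxy]-1-(3,4-dimethoxyphenyl)-3-[(triisopropylsilyl)oxy]propan-1-ol
Product: 18 (1S,2S)-2-[2-(benzyloxy)-4-(4,5-dihydro-1,2-oxazol-3-yl)-6-methoxyphenoxy]-1-(3,4-dimethoxyphenyl)propane-1,3-diol
Conditions: TBAF, THF, 0 °C to rt
Reagents that add atoms: none
Why: Fluoride-induced desilylation, placed before the ketone is unmasked so that the basic fluoride never meets a β-hydroxy ketone that could eliminate water.

Step 13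
Reactants: 18 (1S,2S)-2-[2-(benzyloxy)-4-(4,5-dihydro-1,2-oxazol-3-yl)-6-methoxyphenoxy]-1-(3,4-dimethoxyphenyl)propane-1,3-diol
Product: 19 1-{3-(benzyloxy)-4-{[(1S,2S)-1-(3,4-dimethoxyphenyl)-1,3-dihydroxypropan-2-yl]oxy}-5-methoxyphenyl}-3-hydroxypropan-1-one
Conditions: H2 (1 atm), Raney Ni, B(OH)3, MeOH/H2O (5:1), rt
Reagents that add atoms: water, O
Why: Raney nickel hydrogenolysis of the isoxazoline N–O bond gives the β-hydroxy imine, which the boric acid buffer hydrolyses to the β-hydroxy ketone before the C=N bond can be reduced; C7 and C8 are untouched, and any benzyl ether lost here only anticipates step 14.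

Step 14
Reactants: 19 1-{3-(benzyloxy)-4-{[(1S,2S)-1-(3,4-dimethoxyphenyl)-1,3-dihydroxypropan-2-yl]oxy}-5-methoxyphenyl}-3-hydroxypropan-1-one
Product: 20 1-{4-{[(1S,2S)-1-(3,4-dimethoxyphenyl)-1,3-dihydroxypropan-2-yl]oxy}-3-hydroxy-5-methoxyphenyl}-3-hydroxypropan-1-one
Conditions: H2 (1 atm), Pd/C (10%), EtOAc, rt, stopped at full conversion
Reagents that add atoms: none
Why: Catalytic hydrogenolysis of the phenolic benzyl ether; in neutral ethyl acetate the aryl ketone and the secondary C7 benzylic alcohol (deactivated by the neighbouring C8 oxygen) should be reduced much more slowly than the O-benzyl group is cleaved.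

## Compound list

1 | 3,4-dihydroxy-5-methoxybenzaldehyde | COc1cc(C=O)cc(O)c1O | starting material
2 | 3-(benzyloxy)-4-hydroxy-5-methoxybenzaldehyde | COc1cc(C=O)cc(OCc2ccccc2)c1O | intermediate
3 | diethyl bromomalonate | CCOC(=O)C(Br)C(=O)OCC | starting material
4 | diethyl 2-[2-(benzyloxy)-4-formyl-6-methoxyphenoxy]malonate | CCOC(=O)C(Oc1c(OCc2ccccc2)cc(C=O)cc1OC)C(=O)OCC | intermediate
5 | diethyl 2-{2-(benzyloxy)-4-[(E)-(hydroxyimino)methyl]-6-methoxyphenoxy}malonate | CCOC(=O)C(Oc1c(OCc2ccccc2)cc(/C=N/O)cc1OC)C(=O)OCC | intermediate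
6 | (E)-3-(benzyloxy)-4-[(1,3-dihydroxypropan-2-yl)oxy]-5-methoxybenzaldehyde oxime | OCC(CO)Oc1c(OCc2ccccc2)cc(/C=N/O)cc1OC | intermediate
7 | ethylene | C=C | starting material
8 | (Z)-3-(benzyloxy)-4-[(1,3-dihydroxypropan-2-yl)oxy]-N-hydroxy-5-methoxybenzimidoyl chloride (hydroximoyl chloride, formed in the flask) | OCC(CO)Oc1c(OCc2ccccc2)cc(/C(Cl)=N/O)cc1OC | intermediate
9 | 3-(benzyloxy)-4-[(1,3-dihydroxypropan-2-yl)oxy]-5-methoxybenzonitrile oxide (formed in the flask) | OCC(CO)Oc1c(OCc2ccccc2)cc(C#[N+][O-])cc1OC | intermediate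
10 | 2-[2-(benzyloxy)-4-(4,5-dihydro-1,2-oxazol-3-yl)-6-methoxyphenoxy]propane-1,3-diol | OCC(CO)Oc1c(OCc2ccccc2)cc(C2=NOCC2)cc1OC | intermediate
11 | (2S)-2-[2-(benzyloxy)-4-(4,5-dihydro-1,2-oxazol-3-yl)-6-methoxyphenoxy]-3-hydroxypropyl acetate | CC(=O)OC[C@H](CO)Oc1c(OCc2ccccc2)cc(C2=NOCC2)cc1OC | intermediate
12 | (2R)-2-[2-(benzyloxy)-4-(4,5-dihydro-1,2-oxazol-3-yl)-6-methoxyphenoxy]-3-[(triisopropylsilyl)oxy]propyl acetate | CC(=O)OC[C@H](CO[Si](C(C)C)(C(C)C)C(C)C)Oc1c(OCc2ccccc2)cc(C2=NOCC2)cc1OC | intermediate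
13 | (2R)-2-[2-(benzyloxy)-4-(4,5-dihydro-1,2-oxazol-3-yl)-6-methoxyphenoxy]-3-[(triisopropylsilyl)oxy]propan-1-ol | OC[C@H](CO[Si](C(C)C)(C(C)C)C(C)C)Oc1c(OCc2ccccc2)cc(C2=NOCC2)cc1OC | intermediate
14 | (2S)-2-[2-(benzyloxy)-4-(4,5-dihydro-1,2-oxazol-3-yl)-6-methoxyphenoxy]-3-[(triisopropylsilyl)oxy]propanal | O=C[C@H](CO[Si](C(C)C)(C(C)C)C(C)C)Oc1c(OCc2ccccc2)cc(C2=NOCC2)cc1OC | intermediate
15 | 4-bromo-1,2-dimethoxybenzene | COc1ccc(Br)cc1OC | starting material
16 | 3,4-dimethoxyphenylmagnesium bromide | COc1ccc([Mg]Br)cc1OC | intermediate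
17 | (1S,2S)-2-[2-(benzyloxy)-4-(4,5-dihydro-1,2-oxazol-3-yl)-6-methoxyphenoxy]-1-(3,4-dimethoxyphenyl)-3-[(triisopropylsilyl)oxy]propan-1-ol (threo, 7S,8S) | COc1ccc([C@H](O)[C@H](CO[Si](C(C)C)(C(C)C)C(C)C)Oc2c(OCc3ccccc3)cc(C3=NOCC3)cc2OC)cc1OC | intermediate
18 | (1S,2S)-2-[2-(benzyloxy)-4-(4,5-dihydro-1,2-oxazol-3-yl)-6-methoxyphenoxy]-1-(3,4-dimethoxyphenyl)propane-1,3-diol | COc1ccc([C@H](O)[C@H](CO)Oc2c(OCc3ccccc3)cc(C3=NOCC3)cc2OC)cc1OC | intermediate
19 | 1-{3-(benzyloxy)-4-{[(1S,2S)-1-(3,4-dimethoxyphenyl)-1,3-dihydroxypropan-2-yl]oxy}-5-methoxyphenyl}-3-hydroxypropan-1-one | COc1ccc([C@H](O)[C@H](CO)Oc2c(OCc3ccccc3)cc(C(=O)CCO)cc2OC)cc1OC | intermediate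
20 | 1-{4-{[(1S,2S)-1-(3,4-dimethoxyphenyl)-1,3-dihydroxypropan-2-yl]oxy}-3-hydroxy-5-methoxyphenyl}-3-hydroxypropan-1-one (CNP0188882.1) | COc1ccc([C@H](O)[C@H](CO)Oc2c(O)cc(C(=O)CCO)cc2OC)cc1OC | target

## Step count and risks

Total steps: 14. Longest linear sequence: 13 steps (1 to 20 through steps 1–9 and 11–14; step 10 is the one-step branch to the Grignard reagent).

Steps most likely to fail:

Step 11. The aryl ether oxygen is a weak donor, so non-chelated Felkin-type addition may compete and erode the threo preference; partial enolisation of the aldehyde would also erode C8. The fallback sets out from 14 and 16 and gives up stereocontrol in the C–C bond formation. The crude adduct, 17 mixed with its C7 epimer (1R,2S)-2-[2-(benzyloxy)-4-(4,5-dihydro-1,2-oxazol-3-yl)-6-methoxyphenoxy]-1-(3,4-dimethoxyphenyl)-3-[(triisopropylsilyl)oxy]propan-1-ol F1, is oxidised with DMP in CH2Cl2 to the single ketone (2S)-2-[2-(benzyloxy)-4-(4,5-dihydro-1,2-oxazol-3-yl)-6-methoxyphenoxy]-1-(3,4-dimethoxyphenyl)-3-[(triisopropylsilyl)oxy]propan-1-one F2. F2 is then reduced with LiBH(s-Bu)3 in THF at −78 °C. In the Felkin–Anh arrangement the bulky hydride enters anti to the C8 aryloxy group and past the C8 hydrogen, which for the (8S) ketone should give the (7S) alcohol, so the sequence comes back to the route at 17.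

Step 6. The enzyme may discriminate poorly between the two enantiotopic hydroxymethyl groups of this hindered 2-aryloxy diol, or acylate the wrong one. The fallback sets out from 10 and replaces biocatalysis by a chiral metal catalyst. Desymmetrising benzoylation uses vinyl benzoate and the dinuclear zinc catalyst formed from ZnEt2 and the ProPhenol ligand 2,6-bis{[2-(hydroxydiphenylmethyl)pyrrolidin-1-yl]methyl}-4-methylphenol in toluene at −15 °C. Both antipodes of the ligand are available, so the one that delivers the required sense is chosen. This should give (2S)-2-[2-(benzyloxy)-4-(4,5-dihydro-1,2-oxazol-3-yl)-6-methoxyphenoxy]-3-hydroxypropyl benzoate F3. Silylation with TIPSOTf and 2,6-lutidine gives (2R)-2-[2-(benzyloxy)-4-(4,5-dihydro-1,2-oxazol-3-yl)-6-methoxyphenoxy]-3-[(triisopropylsilyl)oxy]propyl benzoate F4, and methanolysis with K2CO3 in MeOH returns to the route at 13.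

Step 1. Regiocontrol in the dianion alkylation may be lost, with benzylation at O4 or at both oxygens. The fallback sets out from 1 and uses the opposite, acidity-driven selectivity with a temporary group. Allyl bromide with Li2CO3 in DMF alkylates only the more acidic 4-hydroxyl (para to the formyl group) to give 4-(allyloxy)-3-hydroxy-5-methoxybenzaldehyde F5. Benzylation with BnBr and K2CO3 in DMF gives 4-(allyloxy)-3-(benzyloxy)-5-methoxybenzaldehyde F6. Deallylation with Pd(PPh3)4 (cat.) and morpholine in THF leaves the benzyl ether alone and returns to the route at 2.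

## Further compounds

F1 | step 11 | (1R,2S)-2-[2-(benzyloxy)-4-(4,5-dihydro-1,2-oxazol-3-yl)-6-methoxyphenoxy]-1-(3,4-dimethoxyphenyl)-3-[(triisopropylsilyl)oxy]propan-1-ol | COc1ccc([C@@H](O)[C@H](CO[Si](C(C)C)(C(C)C)C(C)C)Oc2c(OCc3ccccc3)cc(C3=NOCC3)cc2OC)cc1OC
F2 | step 11 | (2S)-2-[2-(benzyloxy)-4-(4,5-dihydro-1,2-oxazol-3-yl)-6-methoxyphenoxy]-1-(3,4-dimethoxyphenyl)-3-[(triisopropylsilyl)oxy]propan-1-one | COc1ccc(C(=O)[C@H](CO[Si](C(C)C)(C(C)C)C(C)C)Oc2c(OCc3ccccc3)cc(C3=NOCC3)cc2OC)cc1OC
F3 | step 6 | (2S)-2-[2-(benzyloxy)-4-(4,5-dihydro-1,2-oxazol-3-yl)-6-methoxyphenoxy]-3-hydroxypropyl benzoate | O=C(OC[C@H](CO)Oc1c(OCc2ccccc2)cc(C2=NOCC2)cc1OC)c1ccccc1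
F4 | step 6 | (2R)-2-[2-(benzyloxy)-4-(4,5-dihydro-1,2-oxazol-3-yl)-6-methoxyphenoxy]-3-[(triisopropylsilyl)oxy]propyl benzoate | O=C(OC[C@H](CO[Si](C(C)C)(C(C)C)C(C)C)Oc1c(OCc2ccccc2)cc(C2=NOCC2)cc1OC)c1ccccc1
F5 | step 1 | 4-(allyloxy)-3-hydroxy-5-methoxybenzaldehyde | C=CCOc1c(O)cc(C=O)cc1OC
F6 | step 1 | 4-(allyloxy)-3-(benzyloxy)-5-methoxybenzaldehyde | C=CCOc1c(OCc2ccccc2)cc(C=O)cc1OC
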